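## Retrosynthetic overview

1. Peperomin C ⇐ reductive removal of a C5 acetal (saponification, NaBH4, relactonisation) from a 3-methyl-4-(diarylmethyl)-5-menthyloxy-γ-lactone.
2. ⇐ trans-selective enolate methylation (C3–CH3) of the 4-(diarylmethyl)-5-menthyloxy-γ-lactone.
3. ⇐ key C4–CHAr2 bond: intermolecular Michael addition of bis(3,4,5-trimethoxyphenyl)methyllithium to (5S)-5-(d-menthyloxy)furan-2(5H)-one, anti to the acetal substituent.
4. Donor ⇐ benzhydrol ⇐ aryl Grignard + 3,4,5-trimethoxybenzaldehyde; acceptor ⇐ 5-hydroxyfuranone + (+)-menthol ⇐ furfural + O2.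
5. Ring order: the aryl rings are bought; the butenolide ring is made first (furan photooxygenation) and becomes the lactone of the target, opened and re-closed once in the last step.

Assumption: the SMILES is read as the trans-(3S,4S) lactone; the two aryl groups are identical, so the diarylmethyl carbon is not a stereocenter.

## Route

Step 1
Reactants: 1 5-bromo-1,2,3-trimethoxybenzene; 2 3,4,5-trimethoxybenzaldehyde
Product: 4 bis(3,4,5-trimethoxyphenyl)methanol, via arylmagnesium bromide 3 (not isolated)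
Conditions: 1, Mg turnings, I2 (cat.), THF, 50 °C; then 2, THF, 0 °C to rt; sat. aq. NH4Cl
Reagents that add atoms: none
Why: Grignard addition of an arylmagnesium halide to a non-enolisable aromatic aldehyde reliably gives the symmetrical benzhydrol, and no stereocenter arises because both aryl groups are the same.

Step 2
Reactants: 4 bis(3,4,5-trimethoxyphenyl)methanol
Product: 5 bis(3,4,5-trimethoxyphenyl)methane
Conditions: Et3SiH (3 equiv), CF3CO2H (5 equiv, added last), CH2Cl2, 0 °C to rt
Reagents that add atoms: none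
Why: Ionic hydrogenation: the acid ionises the doubly benzylic alcohol to a stabilised benzhydryl cation that excess silane traps by hydride transfer faster than it can alkylate another arene.

Step 3
Reactants: 6 furfural
Product: 7 5-hydroxyfuran-2(5H)-one (racemic)
Conditions: O2, visible light, rose bengal (C20H2Cl4I4Na2O5, cat.), MeOH, 20 °C
Reagents that add atoms: oxygen (O2), SMILES O=O
Why: Dye-sensitised photooxygenation: singlet oxygen adds to the furan in a [4+2] cycloaddition and the endoperoxide fragments in methanol, losing the formyl carbon as methyl formate, to give the hydroxybutenolide, whose acetal carbon is racemic and is fixed in step 4.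

Step 4
Reactants: 7 5-hydroxyfuran-2(5H)-one; 8 (+)-menthol [(1S,2R,5S)-2-isopropyl-5-methylcyclohexan-1-ol]
Product: 9 (5S)-5-{[(1S,2R,5S)-2-isopropyl-5-methylcyclohexyl]oxy}furan-2(5H)-one [(5S)-5-(d-menthyloxy)-2(5H)-furanone]
Conditions: (1S)-(+)-camphor-10-sulfonic acid (C10H16O4S, cat.), toluene, reflux, Dean–Stark; crystallisation from hexane, −20 °C; mother liquor re-equilibrated with the acid and recrystallised
Reagents that add atoms: none
Why: Acid-catalysed acetalisation gives both C5 epimers, which interconvert under acid, and the (5S) epimer of the (+)-menthyl series is the crystalline one, so crystallisation with recycling of the mother liquor sets C5.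

Step 5
Reactants: 5 bis(3,4,5-trimethoxyphenyl)methane; 9 (5S)-5-(d-menthyloxy)furan-2(5H)-one
Product: 12 (4R,5S)-4-[bis(3,4,5-trimethoxyphenyl)methyl]-5-{[(1S,2R,5S)-2-isopropyl-5-methylcyclohexyl]oxy}dihydrofuran-2(3H)-one, via diarylmethyllithium 10 (not isolated), via lithium enolate 11 (not isolated)
Conditions: 5 (1.15 equiv), n-BuLi (1.1 equiv), THF, −78 to 0 °C, 1 h; then 9 (1.0 equiv) in THF, −78 °C, 2 h; AcOH, −78 °C
Reagents that add atoms: none
Why: Michael addition: the delocalised benzhydryl carbanion adds to C4 of the butenolide on the face anti to the C5 menthyloxy group (substrate control, 4,5-trans), which sets C4 in the configuration needed for the target.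

Step 6
Reactants: 12 (4R,5S)-4-[bis(3,4,5-trimethoxyphenyl)methyl]-5-(d-menthyloxy)dihydrofuran-2(3H)-one
Product: 14 (3S,4S,5S)-4-[bis(3,4,5-trimethoxyphenyl)methyl]-3-methyl-5-{[(1S,2R,5S)-2-isopropyl-5-methylcyclohexyl]oxy}dihydrofuran-2(3H)-one, via sodium enolate 13 (not isolated)
Conditions: NaN(SiMe3)2 (1.1 equiv), THF, −78 °C, 45 min; MeI (3 equiv), −78 to −40 °C; sat. aq. NH4Cl
Reagents that add atoms: iodomethane (MeI), SMILES CI
Why: Enolate alkylation (SN2): the amide base turns the isolated lactone into its sodium enolate, which is methylated anti to the bulky diarylmethyl group at C4 to give the 3,4-trans (3S) product (C4 is unchanged in space; its descriptor switches from R to S only because the methylated C3 now outranks the diarylmethyl carbon).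

Step 7
Reactants: 14 (3S,4S,5S)-4-[bis(3,4,5-trimethoxyphenyl)methyl]-3-methyl-5-(d-menthyloxy)dihydrofuran-2(3H)-one
Product: 17 peperomin C [(3S,4S)-4-[bis(3,4,5-trimethoxyphenyl)methyl]-3-methyldihydrofuran-2(3H)-one], via aldehyde carboxylate 15 (not isolated), via hydroxy acid 16 (not isolated)
Conditions: NaBH4 (4 equiv), KOH (3 equiv), EtOH/H2O, 0 °C to rt; then 2 M aq. HCl to pH 1, rt
Reagents that add atoms: none
Why: Saponification of the acyl acetal releases the C5 aldehyde and (+)-menthol, NaBH4 reduces the aldehyde as it forms (before it can enolise at C4), and acidification lactonises the γ-hydroxy acid (carried as its carboxylate until then), so both stereocenters are kept and the water taken up is given back.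

## Compound list

1 | 5-bromo-1,2,3-trimethoxybenzene | COc1cc(Br)cc(OC)c1OC | starting material
2 | 3,4,5-trimethoxybenzaldehyde | COc1cc(C=O)cc(OC)c1OC | starting material
3 | 3,4,5-trimethoxyphenylmagnesium bromide (not isolated) | COc1cc([Mg]Br)cc(OC)c1OC | intermediate
4 | bis(3,4,5-trimethoxyphenyl)methanol | COc1cc(C(O)c2cc(OC)c(OC)c(OC)c2)cc(OC)c1OC | intermediate
5 | bis(3,4,5-trimethoxyphenyl)methane | COc1cc(Cc2cc(OC)c(OC)c(OC)c2)cc(OC)c1OC | intermediate
6 | furfural (furan-2-carbaldehyde) | O=Cc1ccco1 | starting material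
7 | 5-hydroxyfuran-2(5H)-one, racemic | O=C1C=CC(O)O1 | intermediate
8 | (+)-menthol, (1S,2R,5S)-2-isopropyl-5-methylcyclohexan-1-ol | O[C@H]1C[C@@H](C)CC[C@@H]1C(C)C | starting material
9 | (5S)-5-{[(1S,2R,5S)-2-isopropyl-5-methylcyclohexyl]oxy}furan-2(5H)-one | O=C1C=C[C@@H](O[C@H]2C[C@@H](C)CC[C@@H]2C(C)C)O1 | intermediate
10 | bis(3,4,5-trimethoxyphenyl)methyllithium (not isolated) | [Li]C(c1cc(OC)c(OC)c(OC)c1)c1cc(OC)c(OC)c(OC)c1 | intermediate
11 | lithium enolate of 12 (not isolated) | [Li]OC1=C[C@H](C(c2cc(OC)c(OC)c(OC)c2)c2cc(OC)c(OC)c(OC)c2)[C@@H](O[C@H]3C[C@@H](C)CC[C@@H]3C(C)C)O1 | intermediate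
12 | (4R,5S)-4-[bis(3,4,5-trimethoxyphenyl)methyl]-5-{[(1S,2R,5S)-2-isopropyl-5-methylcyclohexyl]oxy}dihydrofuran-2(3H)-one | O=C1C[C@H](C(c2cc(OC)c(OC)c(OC)c2)c2cc(OC)c(OC)c(OC)c2)[C@@H](O[C@H]3C[C@@H](C)CC[C@@H]3C(C)C)O1 | intermediate
13 | sodium enolate of 12 (not isolated) | [Na]OC1=C[C@H](C(c2cc(OC)c(OC)c(OC)c2)c2cc(OC)c(OC)c(OC)c2)[C@@H](O[C@H]3C[C@@H](C)CC[C@@H]3C(C)C)O1 | intermediate
14 | (3S,4S,5S)-4-[bis(3,4,5-trimethoxyphenyl)methyl]-3-methyl-5-{[(1S,2R,5S)-2-isopropyl-5-methylcyclohexyl]oxy}dihydrofuran-2(3H)-one | O=C1[C@@H](C)[C@H](C(c2cc(OC)c(OC)c(OC)c2)c2cc(OC)c(OC)c(OC)c2)[C@@H](O[C@H]3C[C@@H](C)CC[C@@H]3C(C)C)O1 | intermediate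
15 | potassium (2S,3S)-3-formyl-2-methyl-4,4-bis(3,4,5-trimethoxyphenyl)butanoate (not isolated) | [K+].[O-]C(=O)[C@@H](C)[C@H](C(c1cc(OC)c(OC)c(OC)c1)c1cc(OC)c(OC)c(OC)c1)C=O | intermediate
16 | (2S,3S)-3-(hydroxymethyl)-2-methyl-4,4-bis(3,4,5-trimethoxyphenyl)butanoic acid (not isolated) | OC(=O)[C@@H](C)[C@H](C(c1cc(OC)c(OC)c(OC)c1)c1cc(OC)c(OC)c(OC)c1)CO | intermediate
17 | peperomin C, (3S,4S)-4-[bis(3,4,5-trimethoxyphenyl)methyl]-3-methyldihydrofuran-2(3H)-one | COc1cc(C(c2cc(OC)c(OC)c(OC)c2)[C@@H]2COC(=O)[C@H]2C)cc(OC)c1OC | target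

## Step count and risks

Total step count: 7. Longest linear sequence: 5 steps (steps 1, 2, 5, 6, 7, or equally steps 3, 4, 5, 6, 7).

The three steps most likely to fail are, in order of risk, step 5, step 7 and step 6.

Step 5 is the most exposed. n-BuLi may lithiate a ring position of 5 instead of the benzhydrylic CH2, and the strongly basic carbanion 10 may attack the carbonyl of 9 or deprotonate its acetal CH. The fallback sets out from 4 and comes back at 12; it uses a sulfur-stabilised, softer and less basic Michael donor and removes the sulfur afterwards. Compound 4 and thiophenol with catalytic 4-methylbenzenesulfonic acid (4-MeC6H4SO3H) in CH2Cl2 give bis(3,4,5-trimethoxyphenyl)methyl phenyl sulfide F1 (SN1 thioetherification through the benzhydryl cation). LiN(i-Pr)2 in THF at −78 °C removes the now far more acidic benzhydrylic proton to give [bis(3,4,5-trimethoxyphenyl)(phenylsulfanyl)methyl]lithium F2. F2 adds to 9 anti to the menthyloxy group to give the lithium enolate F3, which AcOH protonates at −78 °C to (4S,5S)-4-[bis(3,4,5-trimethoxyphenyl)(phenylsulfanyl)methyl]-5-(d-menthyloxy)dihydrofuran-2(3H)-one F4. Bu3SnH with catalytic 2,2'-azobis(2-methylpropanenitrile) in toluene at 90 °C then cleaves the tertiary benzylic C–S bond by a radical chain and delivers 12.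

Step 7 can erode C4 if the transient aldehyde 15 enolises in the basic medium before it is reduced, or can over-reduce the lactone. The fallback sets out from 14 and comes back at 17; it never liberates a free aldehyde in base. LiAlH4 in THF at 0 °C reduces the lactone carbonyl and the acetal carbon to (2S,3S)-2-[bis(3,4,5-trimethoxyphenyl)methyl]-3-methylbutane-1,4-diol F5, with (+)-menthol removed by chromatography. PhI(OAc)2 with catalytic 2,2,6,6-tetramethylpiperidin-1-oxyl (C9H18NO) in CH2Cl2 at rt then oxidises the less hindered primary alcohol, the one next to the methyl-bearing carbon. The hydroxy aldehyde closes to the lactol (3S,4S)-4-[bis(3,4,5-trimethoxyphenyl)methyl]-3-methyltetrahydrofuran-2-ol F6, which is oxidised on to 17. The regioisomeric lactone from oxidation at the other carbinol is the expected minor by-product and is separable.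

Step 6 can stall or lose selectivity because the C5 menthyloxy group sits on the same face as the incoming MeI (1,3-cis), and over-methylation is possible. The fallback sets out from 12 and comes back at 17; it removes the auxiliary first and methylates the unencumbered lactone last. Treating 12 with NaBH4 and KOH in EtOH/H2O, then aq. HCl, passes through potassium (3R)-3-formyl-4,4-bis(3,4,5-trimethoxyphenyl)butanoate F7. Reduction gives (3R)-3-(hydroxymethyl)-4,4-bis(3,4,5-trimethoxyphenyl)butanoic acid F8, which lactonises to (4R)-4-[bis(3,4,5-trimethoxyphenyl)methyl]dihydrofuran-2(3H)-one F9. LiN(SiMe3)2 in THF at −78 °C gives the lithium enolate F10, and MeI alkylates it anti to the diarylmethyl group to give 17. The ee of F9 must be checked by chiral HPLC, because C4 epimerisation at the aldehyde stage would here give the enantiomer and not a separable diastereomer.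

## Further compounds

F1 | step 5 | bis(3,4,5-trimethoxyphenyl)methyl phenyl sulfide | COc1cc(C(Sc2ccccc2)c2cc(OC)c(OC)c(OC)c2)cc(OC)c1OC
F2 | step 5 | [bis(3,4,5-trimethoxyphenyl)(phenylsulfanyl)methyl]lithium | [Li]C(Sc1ccccc1)(c1cc(OC)c(OC)c(OC)c1)c1cc(OC)c(OC)c(OC)c1
F3 | step 5 | lithium enolate of F4 | [Li]OC1=C[C@H](C(Sc2ccccc2)(c2cc(OC)c(OC)c(OC)c2)c2cc(OC)c(OC)c(OC)c2)[C@@H](O[C@H]3C[C@@H](C)CC[C@@H]3C(C)C)O1
F4 | step 5 | (4S,5S)-4-[bis(3,4,5-trimethoxyphenyl)(phenylsulfanyl)methyl]-5-{[(1S,2R,5S)-2-isopropyl-5-methylcyclohexyl]oxy}dihydrofuran-2(3H)-one | O=C1C[C@H](C(Sc2ccccc2)(c2cc(OC)c(OC)c(OC)c2)c2cc(OC)c(OC)c(OC)c2)[C@@H](O[C@H]3C[C@@H](C)CC[C@@H]3C(C)C)O1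
F5 | step 7 | (2S,3S)-2-[bis(3,4,5-trimethoxyphenyl)methyl]-3-methylbutane-1,4-diol | OC[C@@H](C)[C@H](C(c1cc(OC)c(OC)c(OC)c1)c1cc(OC)c(OC)c(OC)c1)CO
F6 | step 7 | (3S,4S)-4-[bis(3,4,5-trimethoxyphenyl)methyl]-3-methyltetrahydrofuran-2-ol (anomer mixture) | OC1[C@@H](C)[C@H](C(c2cc(OC)c(OC)c(OC)c2)c2cc(OC)c(OC)c(OC)c2)CO1
F7 | step 6 | potassium (3R)-3-formyl-4,4-bis(3,4,5-trimethoxyphenyl)butanoate | [K+].[O-]C(=O)C[C@H](C(c1cc(OC)c(OC)c(OC)c1)c1cc(OC)c(OC)c(OC)c1)C=O
F8 | step 6 | (3R)-3-(hydroxymethyl)-4,4-bis(3,4,5-trimethoxyphenyl)butanoic acid | OC(=O)C[C@H](C(c1cc(OC)c(OC)c(OC)c1)c1cc(OC)c(OC)c(OC)c1)CO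
F9 | step 6 | (4R)-4-[bis(3,4,5-trimethoxyphenyl)methyl]dihydrofuran-2(3H)-one | O=C1C[C@H](C(c2cc(OC)c(OC)c(OC)c2)c2cc(OC)c(OC)c(OC)c2)CO1
F10 | step 6 | lithium enolate of F9 | [Li]OC1=C[C@H](C(c2cc(OC)c(OC)c(OC)c2)c2cc(OC)c(OC)c(OC)c2)CO1
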